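**Retrosynthetic overview**
1. 7 ⇒ 6: the ring methyl goes on last, by radical C–H methylation at C5 of the quinone.
2. 6 ⇒ 4: direct oxidation of the mirror-symmetric resorcinol diether. One C–H becomes C=O and one of the two equivalent OMe groups leaves as MeOH, so all ring positions become different in one operation.
3. 4 ⇒ 1 + 2: benzylic C–C bond from the benzyl anion of 3,5-dimethoxytoluene and a C24 bromide.
4. Ring order: no ring is built. The only ring is bought as the benzene ring of 1 and becomes the quinone in step 2.

Assumption: the target has no stereocentre and no stereogenic double bond, so it is achiral and no enantiomer has to be set; the side chain is read as unbranched C25 (pentacosyl, C33H58O3); 1-bromotetracosane is taken as a catalogue chemical.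

**Step 1**
Reactants: 1 3,5-dimethoxytoluene (orcinol dimethyl ether); 2 1-bromotetracosane
Product: 4 1,3-dimethoxy-5-pentacosylbenzene, via (3,5-dimethoxybenzyl)potassium 3 (not isolated)
Conditions: 1 (1.3 equiv), n-BuLi, KOt-Bu, 2,2,6,6-tetramethylpiperidine (1.3 equiv each), THF, −78 °C, 30 min; then 2 (1.0 equiv) in THF, −78 °C to rt
Reagents that add atoms: none
Why: Lateral (benzylic) metalation with a Lochmann–Schlosser-type mixed Li/K amide base followed by SN2 alkylation: the amine shuttles protons so that any ring-metalated species funnels to the delocalised benzyl potassium 3, which is stabilised inductively by the two meta methoxy groups and displaces the unhindered primary bromide, and no stereocentre is formed.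

**Step 2**
Reactants: 4 1,3-dimethoxy-5-pentacosylbenzene
Product: 6 2-methoxy-6-pentacosyl-1,4-benzoquinone, via 2,4-dimethoxy-6-pentacosylphenol 5 (not isolated)
Conditions: MeReO3 (5 mol %), 35% aq H2O2 (6 equiv), AcOH/ClCH2CH2Cl 4:1, 40 °C
Reagents that add atoms: hydrogen peroxide, OO
Why: MeReO3/H2O2 arene-to-quinone oxidation (oxidative dearomatisation by electrophilic hydroxylation, then oxidative demethylation): the rhenium peroxo species transfers oxygen to one of the two equivalent C–H positions that lie ortho to one and para to the other methoxy group (the site where this ring type is also formylated and brominated), and the 4-methoxyphenol 5 so formed is oxidised faster than 4 by ipso attack and loss of methanol, which removes aromaticity and mirror symmetry at once and leaves exactly one methoxy group next to the new C1 carbonyl, with no stereocentre formed.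

**Step 3**
Reactants: 6 2-methoxy-6-pentacosyl-1,4-benzoquinone
Product: 7 5-methoxy-2-methyl-3-pentacosyl-1,4-benzoquinone (5-methoxy-2-methyl-3-pentacosylcyclohexa-2,5-diene-1,4-dione, the target)
Conditions: AgNO3 (0.3 equiv), (NH4)2S2O8 (3 equiv, in portions), AcOH/MeCN/H2O 4:2:1, 75 °C
Reagents that add atoms: acetic acid, CC(=O)O
Why: Jacobsen–Torssell (Minisci-type) silver-catalysed decarboxylative radical alkylation: persulfate raises monovalent to divalent silver, which decarboxylates acetic acid to the methyl radical, and this nucleophilic radical adds at C5, the beta carbon of the enone of the undeactivated C1 carbonyl, in preference to C3, the electron-rich beta carbon of the vinylogous ester, before re-oxidation restores the quinone, with no stereocentre formed.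

**Compound list**
1 | 3,5-dimethoxytoluene | COc1cc(C)cc(OC)c1 | starting material
2 | 1-bromotetracosane | CCCCCCCCCCCCCCCCCCCCCCCCBr | starting material
3 | (3,5-dimethoxybenzyl)potassium | [K+].[CH2-]c1cc(OC)cc(OC)c1 | intermediate
4 | 1,3-dimethoxy-5-pentacosylbenzene | CCCCCCCCCCCCCCCCCCCCCCCCCc1cc(OC)cc(OC)c1 | intermediate
5 | 2,4-dimethoxy-6-pentacosylphenol | CCCCCCCCCCCCCCCCCCCCCCCCCc1cc(OC)cc(OC)c1O | intermediate
6 | 2-methoxy-6-pentacosyl-1,4-benzoquinone | CCCCCCCCCCCCCCCCCCCCCCCCCC1=CC(=O)C=C(OC)C1=O | intermediate
7 | 5-methoxy-2-methyl-3-pentacosyl-1,4-benzoquinone | CCCCCCCCCCCCCCCCCCCCCCCCCC1=C(C)C(=O)C=C(OC)C1=O | target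

**Total step count:** 3
**Longest linear sequence:** 3 (1 → 4 → 6 → 7)

**Steps most likely to fail**

First, step 2. The risks are oxygen transfer to the position between the two methoxy groups, over-oxidation of the quinone, and poor solubility of the waxy arene. The fallback sets out from 4 and comes back at 6. It breaks the symmetry by nucleophilic mono-demethylation with NaSEt in DMF at 140 °C. The phenoxide that forms shields the second ether, so the reaction stops at 3-methoxy-5-pentacosylphenol F2. A Teuber oxidation follows with (KSO3)2NO (2.2 equiv) in KH2PO4 buffer/CH2Cl2 with a quaternary ammonium phase-transfer salt at rt. It places the new carbonyl para to the hydroxyl, between the methoxy group and the chain, and gives 6.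

Second, step 3. The risks are incomplete conversion, a second methylation at C3, and poor mixing of the lipophilic quinone with the aqueous oxidant. Since 6 and 7 differ by only one CH2, leftover 6 is best removed with a water-soluble thiol, which adds to its free C5. The fallback sets out from 4 and comes back at 7, and it installs the methyl group before the ring is oxidised. Vilsmeier–Haack formylation (POCl3, DMF, 0 to 70 °C) attacks one of the two equivalent positions ortho to the chain and gives 2,4-dimethoxy-6-pentacosylbenzaldehyde F3. Ionic hydrogenation (Et3SiH, CF3CO2H, CH2Cl2, rt) reduces the electron-rich aldehyde to 1,5-dimethoxy-2-methyl-3-pentacosylbenzene F4. The MeReO3/H2O2/AcOH oxidation of step 2 then hydroxylates the C–H para to the methoxy group that sits next to the methyl, expels that methoxy group as methanol, and gives 7 directly.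

Third, step 1. The risks are persistent ring metalation between the methoxy groups, precipitation of 2 at low temperature, and some E2 elimination. The fallback sets out from 2 and comes back at 4, with the polarity of the same bond reversed. Mg turnings in THF at 50 °C convert 2 into tetracosylmagnesium bromide F1. F1 is coupled with bought 3,5-dimethoxybenzyl bromide (COc1cc(CBr)cc(OC)c1) under Li2CuCl4 (3 mol %) in THF at 0 °C, a Kochi-type copper-catalysed sp3–sp3 coupling, to give 4.

**Further compounds**
F1 | step 1 | tetracosylmagnesium bromide | CCCCCCCCCCCCCCCCCCCCCCCC[Mg]Br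
F2 | step 2 | 3-methoxy-5-pentacosylphenol | CCCCCCCCCCCCCCCCCCCCCCCCCc1cc(O)cc(OC)c1
F3 | step 3 | 2,4-dimethoxy-6-pentacosylbenzaldehyde | CCCCCCCCCCCCCCCCCCCCCCCCCc1cc(OC)cc(OC)c1C=O
F4 | step 3 | 1,5-dimethoxy-2-methyl-3-pentacosylbenzene | CCCCCCCCCCCCCCCCCCCCCCCCCc1cc(OC)cc(OC)c1C
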